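The ring (numbered C1 methoxy/prenyl carbon, C2 ketone, C3 acyl, C4, C5 prenyl, C6) is cut at C1–C2 and C3–C4. Because C1 and C4 are para and both oxygenated, the C1 oxygen is taken as the ring oxygen of a fully substituted 2-silyloxyfuran, with furan C5 and C2 becoming C1 and C4. One scandium-catalysed operation adds this furan to an ethoxy alkynone, closes the carbocycle as a 7-oxanorbornadiene, sets the quaternary C1 stereocentre and cleaves the oxygen bridge at C4 only, leaving a non-aromatisable cyclohexa-2,5-dienone. The precursors are 2-(tert-butyldimethylsilyloxy)-4-methoxy-3,5-diprenylfuran and 1-ethoxy-5-phenylpent-1-yn-3-one; silyl-to-methyl exchange at C1 and hydrolysis of two vinylogous esters finish the target.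

Key step: step 7

Assumption: the target is one enol tautomer of a cyclic β-triketone, so every tautomer of the final product is the same compound; its only stereocentre is S in the drawn tautomer. The sense of induction of the scandium catalyst is assumed, and the ligand antipode that gives the S centre would be chosen by experiment. C1–C6 in the Why lines mean the target ring positions defined above; compound names use their own locants.

Step 1
Reactants: 1 tetronic acid; 2 prenyl bromide
Product: 3 4-hydroxy-3-(3-methylbut-2-enyl)furan-2(5H)-one
Conditions: 1 (2 equiv), 2 (1 equiv), Pd(PPh3)4 (2 mol %, zerovalent palladium), K2CO3 (2 equiv), THF/DMF, 0 °C → rt; aq. HCl to pH 2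
Reagents that add atoms: none
Why: Tsuji–Trost allylation, in which the soft tetronate anion attacks the unsubstituted terminus of the π-(1,1-dimethylallyl)palladium complex through its α-carbon, any O-prenyl ether from direct substitution is re-ionised by the zerovalent palladium catalyst and funnelled to the C-alkylated enol, and the excess of 1 holds back a second alkylation.

Step 2
Reactants: 3 4-hydroxy-3-(3-methylbut-2-enyl)furan-2(5H)-one
Product: 4 4-methoxy-3-(3-methylbut-2-enyl)furan-2(5H)-one
Conditions: Me2SO4 (1.2 equiv), K2CO3 (1.5 equiv), acetone, reflux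
Reagents that add atoms: dimethyl sulfate, COS(=O)(=O)OC
Why: Williamson-type O-alkylation of the vinylogous acid with a hard methylating agent should give the 4-methyl ether, the α-carbon being substituted and hindered.

Step 3
Reactants: 4 4-methoxy-3-(3-methylbut-2-enyl)furan-2(5H)-one; 2 prenyl bromide
Product: 6 4-methoxy-3,5-bis(3-methylbut-2-enyl)furan-2(5H)-one (racemic), via lithium furan-2-olate 5 (not isolated)
Conditions: LiN(iPr)2 (1.05 equiv), THF, −78 °C, 30 min; then 2 (1.1 equiv), DMPU, −78 → −40 °C
Reagents that add atoms: none
Why: γ-Deprotonation gives the aromatic lithium furan-2-olate, which undergoes vinylogous enolate alkylation at the γ-carbon because the α-carbon is blocked and γ-attack restores the conjugated butenolide; the new stereocentre forms as a racemate and is erased in step 4.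

Step 4
Reactants: 6 4-methoxy-3,5-bis(3-methylbut-2-enyl)furan-2(5H)-one (racemic)
Product: 7 2-(tert-butyldimethylsilyloxy)-4-methoxy-3,5-bis(3-methylbut-2-enyl)furan
Conditions: TBSOTf (1.2 equiv), Et3N (1.5 equiv), CH2Cl2, 0 °C; filtration through basic alumina, used at once
Reagents that add atoms: tert-butyldimethylsilyl trifluoromethanesulfonate, CC(C)(C)[Si](C)(C)OS(=O)(=O)C(F)(F)F
Why: Soft enolisation by silyl triflate and amine (silyl dienol ether formation) converts the γ-CH butenolide into the aromatic 2-silyloxyfuran, and both enantiomers of 6 converge on achiral 7.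

Step 5
Reactants: 8 3-phenylpropanoyl chloride
Product: 9 N-methoxy-N-methyl-3-phenylpropanamide
Conditions: MeNH(OMe)·HCl (1.1 equiv), Et3N (2.2 equiv), CH2Cl2, 0 °C → rt
Reagents that add atoms: N,O-dimethylhydroxylamine hydrochloride, CNOC.Cl
Why: Nucleophilic acyl substitution of the acid chloride by the hydroxylamine (Weinreb amide formation) is fast and has no competing site.

Step 6
Reactants: 10 ethoxyacetylene; 9 N-methoxy-N-methyl-3-phenylpropanamide
Product: 12 1-ethoxy-5-phenylpent-1-yn-3-one, via lithium ethoxyacetylide 11 (not isolated)
Conditions: 10 (1.3 equiv), n-BuLi (1.25 equiv), THF, −78 °C; then 9, −78 → −40 °C; AcOH in THF at −78 °C, then cold water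
Reagents that add atoms: none
Why: Weinreb ketone synthesis, in which the chelated tetrahedral adduct prevents a second addition and the cold acidic quench protonates the released hydroxylamine so that it should not add to the push–pull ynone.

Step 7
Reactants: 7 2-(tert-butyldimethylsilyloxy)-4-methoxy-3,5-bis(3-methylbut-2-enyl)furan; 12 1-ethoxy-5-phenylpent-1-yn-3-one
Product: 14 (S)-4-(tert-butyldimethylsilyloxy)-3-ethoxy-5-methoxy-4,6-bis(3-methylbut-2-enyl)-2-(3-phenylpropanoyl)cyclohexa-2,5-dien-1-one, via 7-oxanorbornadiene cycloadduct 13 (not isolated)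
Conditions: 7 (1.3 equiv), Sc(OSO2CF3)3 (10 mol %, trivalent scandium), chiral N,N′-dioxide ligand (12 mol %; bis(2,6-diisopropylanilide) from (S)-pipecolic acid, propane-1,3-diyl linker), 4 Å molecular sieves, CH2Cl2, −40 → −20 °C
Reagents that add atoms: none
Why: Proposed new method: the scandium complex binds the ketone oxygen of 12 and makes the ethoxy-bearing alkyne carbon oxocarbenium-like, so the prenyl-bearing C5 of furan 7 adds to it (vinylogous Mukaiyama–Michael step, bond C1–C2), and the scandium allenolate then attacks through its α-carbon the silyloxocarbenium carbon of the butenolide just formed (bond C3–C4), closing the carbocycle in a stepwise polar 4+2 mode, a 6-(enolexo)-exo-trig closure that gives 7-oxanorbornadiene 13. Collapse of the bridgehead silyl ketal at C4, driven by bicyclic strain and the silyloxy lone pair, breaks only the C4–O bridge bond, and the silyl group is relayed through silyl triflate to the tertiary C1 oxygen, giving 14, which cannot aromatise because C1 is quaternary. The closest known reactions are the Diels–Alder reaction of furans with acetylenic ketones followed by opening of the 7-oxanorbornadiene, and the catalytic asymmetric vinylogous Mukaiyama–Michael addition of 2-silyloxyfurans that gives γ-quaternary butenolides. The one stereocentre (C1) is set in the first bond formation by the chiral N,N′-dioxide pocket around trivalent scandium, which exposes one face of the planar furan C5 to the bound ynone, and the C1–O bond is never broken afterwards. The step needs bonding of furan C5 to the ethoxy-bearing alkyne carbon, secured by the matched push–pull polarisation (C5 is the vinylogous terminus of the silyl ketene acetal, reinforced by the 4-methoxy group, while furan C3 is blocked by prenyl), and bridge cleavage on the C4 side only, secured because only C4 carries an oxygen donor.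

Step 8
Reactants: 14 (S)-4-(tert-butyldimethylsilyloxy)-3-ethoxy-5-methoxy-4,6-bis(3-methylbut-2-enyl)-2-(3-phenylpropanoyl)cyclohexa-2,5-dien-1-one
Product: 15 (S)-3-ethoxy-4-hydroxy-5-methoxy-4,6-bis(3-methylbut-2-enyl)-2-(3-phenylpropanoyl)cyclohexa-2,5-dien-1-one
Conditions: Bu4NF (1.5 equiv), AcOH (1.5 equiv), THF, 0 °C → rt
Reagents that add atoms: none
Why: Fluoride-induced Si–O cleavage (desilylation) under acetic acid buffering should deliver the tertiary alcohol without a free alkoxide, so the enol ethers, the prenyl groups and the C1 configuration stay untouched.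

Step 9
Reactants: 15 (S)-3-ethoxy-4-hydroxy-5-methoxy-4,6-bis(3-methylbut-2-enyl)-2-(3-phenylpropanoyl)cyclohexa-2,5-dien-1-one
Product: 17 (S)-3-ethoxy-4,5-dimethoxy-4,6-bis(3-methylbut-2-enyl)-2-(3-phenylpropanoyl)cyclohexa-2,5-dien-1-one, via potassium tertiary alkoxide 16 (not isolated)
Conditions: KN(SiMe3)2 (1.05 equiv), THF, −78 °C, 5 min; then MeOSO2CF3 (1.5 equiv), −78 → −40 °C; Et3N quench
Reagents that add atoms: methyl trifluoromethanesulfonate, COS(=O)(=O)C(F)(F)F
Why: Williamson etherification, in which kinetic O–H deprotonation at −78 °C and immediate trapping of the hindered alkoxide by methyl triflate should outrun enolisation of the side-chain ketone and any sigmatropic shift of the prenyl group; the C–O bond of the stereocentre is not touched.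

Step 10
Reactants: 17 (S)-3-ethoxy-4,5-dimethoxy-4,6-bis(3-methylbut-2-enyl)-2-(3-phenylpropanoyl)cyclohexa-2,5-dien-1-one
Product: 18 (S)-3,5-dihydroxy-6-methoxy-4,6-bis(3-methylbut-2-enyl)-2-(3-phenylpropanoyl)cyclohexa-2,4-dien-1-one (CNP0319461.1)
Conditions: LiOH·H2O (10 equiv), 1,4-dioxane/H2O 3:1, rt then 70 °C; cold 1 M HCl to pH 3
Reagents that add atoms: lithium hydroxide, [Li+].[OH-]
Why: Saponification of the two vinylogous esters by addition–elimination of hydroxide, first at the doubly activated C2 and then on heating at C6, should release the β-triketone as its enolate, while the tertiary C1 methyl ether is not a vinylogous ester and the quaternary stereocentre cannot epimerise.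

Compound list
1 | tetronic acid (4-hydroxyfuran-2(5H)-one) | O=C1C=C(O)CO1 | starting material
2 | prenyl bromide (1-bromo-3-methylbut-2-ene) | CC(C)=CCBr | starting material
3 | 4-hydroxy-3-(3-methylbut-2-enyl)furan-2(5H)-one | O=C1OCC(O)=C1CC=C(C)C | intermediate
4 | 4-methoxy-3-(3-methylbut-2-enyl)furan-2(5H)-one | COC1=C(CC=C(C)C)C(=O)OC1 | intermediate
5 | lithium 4-methoxy-3-(3-methylbut-2-enyl)furan-2-olate (not isolated) | [Li+].[O-]c1occ(OC)c1CC=C(C)C | intermediate
6 | 4-methoxy-3,5-bis(3-methylbut-2-enyl)furan-2(5H)-one, racemic at C5 | COC1=C(CC=C(C)C)C(=O)OC1CC=C(C)C | intermediate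
7 | 2-(tert-butyldimethylsilyloxy)-4-methoxy-3,5-bis(3-methylbut-2-enyl)furan | COc1c(CC=C(C)C)oc(O[Si](C)(C)C(C)(C)C)c1CC=C(C)C | intermediate
8 | 3-phenylpropanoyl chloride | O=C(Cl)CCc1ccccc1 | starting material
9 | N-methoxy-N-methyl-3-phenylpropanamide | CON(C)C(=O)CCc1ccccc1 | intermediate
10 | ethoxyacetylene (ethoxyethyne) | CCOC#C | starting material
11 | lithium ethoxyacetylide (not isolated) | [Li+].[C-]#COCC | intermediate
12 | 1-ethoxy-5-phenylpent-1-yn-3-one | CCOC#CC(=O)CCc1ccccc1 | intermediate
13 | (1S,4S)-4-(tert-butyldimethylsilyloxy)-2-ethoxy-6-methoxy-1,5-bis(3-methylbut-2-enyl)-3-(3-phenylpropanoyl)-7-oxabicyclo[2.2.1]hepta-2,5-diene (not isolated; the prenyl-bearing bridgehead becomes the S centre of 14) | CC(C)=CC[C@]12O[C@](O[Si](C)(C)C(C)(C)C)(C(CC=C(C)C)=C1OC)C(C(=O)CCc3ccccc3)=C2OCC | intermediate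
14 | (S)-4-(tert-butyldimethylsilyloxy)-3-ethoxy-5-methoxy-4,6-bis(3-methylbut-2-enyl)-2-(3-phenylpropanoyl)cyclohexa-2,5-dien-1-one | CC(C)(C)[Si](C)(C)O[C@]1(CC=C(C)C)C(OCC)=C(C(=O)CCc2ccccc2)C(=O)C(CC=C(C)C)=C1OC | intermediate
15 | (S)-3-ethoxy-4-hydroxy-5-methoxy-4,6-bis(3-methylbut-2-enyl)-2-(3-phenylpropanoyl)cyclohexa-2,5-dien-1-one | O[C@]1(CC=C(C)C)C(OCC)=C(C(=O)CCc2ccccc2)C(=O)C(CC=C(C)C)=C1OC | intermediate
16 | potassium alkoxide of 15 (not isolated) | [K+].[O-][C@]1(CC=C(C)C)C(OCC)=C(C(=O)CCc2ccccc2)C(=O)C(CC=C(C)C)=C1OC | intermediate
17 | (S)-3-ethoxy-4,5-dimethoxy-4,6-bis(3-methylbut-2-enyl)-2-(3-phenylpropanoyl)cyclohexa-2,5-dien-1-one | CO[C@]1(CC=C(C)C)C(OCC)=C(C(=O)CCc2ccccc2)C(=O)C(CC=C(C)C)=C1OC | intermediate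
18 | (S)-3,5-dihydroxy-6-methoxy-4,6-bis(3-methylbut-2-enyl)-2-(3-phenylpropanoyl)cyclohexa-2,4-dien-1-one (CNP0319461.1) | CO[C@]1(CC=C(C)C)C(=O)C(C(=O)CCc2ccccc2)=C(O)C(CC=C(C)C)=C1O | target

Total step count: 10. Longest linear sequence: 8 steps (steps 1–4 and 7–10); steps 5–6 form the second branch.

Steps most likely to fail

Step 7 (proposed new method). Several processes could defeat it:
- The sequence may stop after the first C–C bond, with silyl transfer to the allenolate giving an open-chain Michael adduct.
- Silyl triflate released in the cycle may drive a racemic background reaction.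
- Facial selectivity at the furan carbon may be poor, because the stereocentre forms far from the metal-bound carbonyl.
- Traces of water may hydrate the ynol ether.
- The Lewis acid may induce a 1,2-prenyl shift in the product.

The fallback sets out from 7 (with 12) and returns at 14. It relies on the known thermal Diels–Alder reactivity of 2-silyloxyfurans toward acetylenic ketones: heating in toluene at 80 °C with 2,6-di-tert-butylpyridine should give the racemic 7-oxanorbornadiene cycloadduct F1. This should open, if necessary after addition of catalytic achiral TBSOTf, to the racemic silyl ether of the dienone F2. Preparative chromatography on a chiral stationary phase should then deliver 14 and remove its mirror image.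

Step 9. The tertiary alkoxide may transfer a proton from the side-chain ketone and lead to C-methylation. It may also lose or shift its prenyl group by a sigmatropic pathway, or react too slowly for steric reasons, so that excess methyl triflate alkylates the ring carbonyl oxygen. The fallback sets out from 15 and returns at 17 without a new compound (F0). It replaces anionic etherification by acid-promoted diazoalkane O-methylation of the neutral alcohol (Me3SiCHN2, aqueous HBF4, CH2Cl2, 0 °C), so no alkoxide is formed. Any exchange of alkyl groups on the enol ether oxygens would be harmless, since these are removed in step 10.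

Step 10. After the first hydrolysis the ring is an enolate anion, so the second dealkylation at C6 may stall. Forcing may cause retro-Claisen loss of the acyl chain, and too strong acidification may cyclise a prenyl group onto an enol oxygen. The fallback sets out from 17 and returns at 18 in two stages. LiOH in THF/H2O at 0 °C → rt should cleave only the activated ethoxy group and give the mono methyl ether (S)-3-hydroxy-5,6-dimethoxy-4,6-bis(3-methylbut-2-enyl)-2-(3-phenylpropanoyl)cyclohexa-2,4-dien-1-one F3. The remaining enol methyl ether would then be removed by nucleophilic O-demethylation at the methyl carbon (LiCl, DMSO, 120 °C), a method established for vinylogous methyl esters next to prenyl groups.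

Further compounds
F1 | step 7 | racemic 4-(tert-butyldimethylsilyloxy)-2-ethoxy-6-methoxy-1,5-bis(3-methylbut-2-enyl)-3-(3-phenylpropanoyl)-7-oxabicyclo[2.2.1]hepta-2,5-diene | CC(C)=CCC12OC(O[Si](C)(C)C(C)(C)C)(C(CC=C(C)C)=C1OC)C(C(=O)CCc3ccccc3)=C2OCC
F2 | step 7 | racemic 4-(tert-butyldimethylsilyloxy)-3-ethoxy-5-methoxy-4,6-bis(3-methylbut-2-enyl)-2-(3-phenylpropanoyl)cyclohexa-2,5-dien-1-one | CC(C)(C)[Si](C)(C)OC1(CC=C(C)C)C(OCC)=C(C(=O)CCc2ccccc2)C(=O)C(CC=C(C)C)=C1OC
F0 | step 9 | none | none
F3 | step 10 | (S)-3-hydroxy-5,6-dimethoxy-4,6-bis(3-methylbut-2-enyl)-2-(3-phenylpropanoyl)cyclohexa-2,4-dien-1-one | CO[C@]1(CC=C(C)C)C(=O)C(C(=O)CCc2ccccc2)=C(O)C(CC=C(C)C)=C1OC
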